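**Assumption:** 4-methylpent-1-en-3-one, 4-[(tert-butyldimethylsilyl)oxy]benzoic acid and (2Z)-2-methylbut-2-enoic acid are bought. Ring positions are cited with azulene locants: C3 carbinol, C3a ring-fusion CH, C4 and C8 oxygenated CH, C6 methyl-bearing alkene carbon, C8a quaternary carbon.

## Retrosynthetic overview

1. Target ⇐ enone diol 12 by C4 benzoylation, 1,2-reduction of the C8 ketone, C8 angeloylation and phenol desilylation.
2. 12 ⇐ acyclic keto aldehyde 7 (an isomer of 12) by a one-flask double cyclisation: an intramolecular Mukaiyama aldol closes the five-membered ring first, then a vinylogous Mukaiyama aldol closes the seven-membered ring.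
3. 7 ⇐ α-quaternary ketone 6 by cleavage of the allyl group to CH2CHO.
4. 6 ⇐ β-keto allyl ester 5 by Pd-catalysed decarboxylative asymmetric allylation; this quaternary carbon is the only centre set by a catalyst, the other four are relayed from it.
5. 5 ⇐ allyl propanoate + 3-methylbut-2-enoyl chloride + 4-methylpent-1-en-3-one.

## Route

Step 1
Reactants: 1 prop-2-en-1-yl propanoate; 2 3-methylbut-2-enoyl chloride
Product: 3 prop-2-en-1-yl 2,5-dimethyl-3-oxohex-4-enoate (racemic)
Conditions: LiN(i-Pr)2 (2.0 equiv), 1 (2.0 equiv), THF, −78 °C; then 2 (1.0 equiv), −78 → 0 °C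
Reagents that add atoms: 3-methylbut-2-enoyl chloride (2), CC(C)=CC(=O)Cl
Why: Crossed Claisen condensation (C-acylation of the ester lithium enolate, the second enolate equivalent absorbing the acidic product proton); the α-centre is racemic and is erased in step 3.

Step 2
Reactants: 3 β-keto ester; 4 4-methylpent-1-en-3-one
Product: 5 prop-2-en-1-yl 2,6-dimethyl-2-(3-methylbut-2-enoyl)-5-oxoheptanoate (racemic)
Conditions: FeCl3·6H2O (5 mol%), CH2Cl2, rt
Reagents that add atoms: 4-methylpent-1-en-3-one (4), C=CC(=O)C(C)C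
Why: Iron-catalysed Michael addition of a 2-substituted β-keto ester to a vinyl ketone under base-free conditions, which avoids enone isomerisation; the quaternary centre is formed racemic and is re-set in step 3.

Step 3
Reactants: 5 Michael adduct
Product: 6 (5S)-2,5,9-trimethyl-5-(prop-2-en-1-yl)dec-2-ene-4,8-dione
Conditions: Pd2(dba)3 (2.5 mol%), (S)-(CF3)3-t-BuPHOX (6 mol%), hexane/toluene 2:1, 25 °C
Reagents that add atoms: none
Why: Tsuji–Stoltz decarboxylative asymmetric allylic alkylation: zerovalent palladium ionises the allyl ester, CO2 is lost and the ligand-bound palladium enolate is allylated at the fully substituted α-carbon, the (S)-ligand being chosen to give the (S) quaternary centre by analogy with 2-allyl-2-methylcycloalkanones.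

Step 4
Reactants: 6 allyl ketone
Product: 7 (3S)-3,7-dimethyl-3-(3-methylbut-2-enoyl)-6-oxooctanal
Conditions: OsO4 (2 mol%), NaIO4 (4 equiv), 2,6-lutidine, 1,4-dioxane/H2O 3:1, rt
Reagents that add atoms: osmium tetroxide, O=[Os](=O)(=O)=O; sodium periodate, [Na+].[O-]I(=O)(=O)=O
Why: Lemieux–Johnson oxidation cleaves the electron-rich terminal alkene and leaves the electron-poor trisubstituted enone alkene alone; the quaternary centre is not touched.

Step 5
Reactants: 7 keto aldehyde
Product: 12 (3R,3aS,4S,8aS)-3,4-dihydroxy-6,8a-dimethyl-3-(propan-2-yl)-2,3,3a,4,5,8a-hexahydroazulen-8(1H)-one, via enol silane 8 (not isolated), via cyclopentane aldehyde 9 (not isolated), via siloxydiene 10 (not isolated), via bis-silyl ether 11 (not isolated)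
Conditions: Me3SiOTf (1.1 equiv), i-Pr2NEt (1.05 equiv), CH2Cl2, −78 °C; then Me3SiOTf (1.3 equiv), i-Pr2NEt (1.2 equiv), −78 → −20 °C; then 1 M HCl, THF, 0 °C
Reagents that add atoms: none
Why: Proposed new method: the aldehyde is silylated fastest to enol silane 8, whose silyl-triflate-promoted 5-exo Mukaiyama aldol onto the isopropyl ketone closes the cyclopentane with the three large groups (acyl arm on C8a, formyl on C3a, isopropyl on C3) mutually trans, which fixes C3a and C3 relative to C8a and removes the only other enolisable ketone; the second portion of reagent then turns the enone (no α′-hydrogen, so only γ-deprotonation) into siloxydiene 10, whose γ-carbon adds to the silyl-activated aldehyde (vinylogous Mukaiyama aldol; α-attack would need a strained trans-fused bicyclo[3.3.0]octane) through the conformer with C=O next to the small C3a–H, giving the (4S) carbinol and the trans-fused ring system; closest known reactions are the one-pot Me3SiOTf/amine enol-silane formation–Mukaiyama aldol and intramolecular vinylogous Mukaiyama aldol ring closures.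

Step 6
Reactants: 12 enone diol; 13 4-[(tert-butyldimethylsilyl)oxy]benzoic acid
Product: 14 C4 4-(silyloxy)benzoate of 12
Conditions: 13 (1.3 equiv), EDC·HCl, DMAP (0.3 equiv), CH2Cl2, 0 °C → rt
Reagents that add atoms: 4-[(tert-butyldimethylsilyl)oxy]benzoic acid (13), OC(=O)c1ccc(O[Si](C)(C)C(C)(C)C)cc1
Why: Steglich esterification; the C4 hydroxyl is the only secondary alcohol present (the C3 hydroxyl is tertiary and inert), so the benzoate is placed regiospecifically with retention at C4.

Step 7
Reactants: 14 enone ester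
Product: 15 (8S)-allylic alcohol
Conditions: NaBH4, CeCl3·7H2O, MeOH, −78 °C
Reagents that add atoms: none
Why: Luche reduction (1,2-selective); hydride is expected to approach the cycloheptenone from the face opposite the angular C8a methyl group, so the new hydroxyl ends up cis to that methyl, i.e. (8S).

Step 8
Reactants: 15 allylic alcohol; 16 (2Z)-2-methylbut-2-enoic acid
Product: 18 C8 angelate, via mixed anhydride 17 (not isolated)
Conditions: 16, 2,4,6-trichlorobenzoyl chloride, Et3N, toluene, rt; then 15, DMAP, toluene, 60 °C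
Reagents that add atoms: (2Z)-2-methylbut-2-enoic acid (16), C/C=C(/C)C(=O)O
Why: Yamaguchi esterification through the pre-formed mixed anhydride acylates the only remaining secondary alcohol with little Z to E isomerisation of the angelate and with retention at C8 (acylation on oxygen).

Step 9
Reactants: 18 silyl-protected diester
Product: 19 CNP0273650.10 (target)
Conditions: Bu4NF, AcOH, THF, 0 °C
Reagents that add atoms: none
Why: Fluoride-mediated cleavage of the aryl silyl ether, buffered with acetic acid so that neither ester migrates nor the angelate isomerises; no stereocentre is involved.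

## Compound list

1 | prop-2-en-1-yl propanoate | CCC(=O)OCC=C | starting material
2 | 3-methylbut-2-enoyl chloride | CC(C)=CC(=O)Cl | starting material
3 | prop-2-en-1-yl 2,5-dimethyl-3-oxohex-4-enoate (racemic) | CC(C)=CC(=O)C(C)C(=O)OCC=C | intermediate
4 | 4-methylpent-1-en-3-one | C=CC(=O)C(C)C | starting material
5 | prop-2-en-1-yl 2,6-dimethyl-2-(3-methylbut-2-enoyl)-5-oxoheptanoate (racemic) | CC(C)=CC(=O)C(C)(CCC(=O)C(C)C)C(=O)OCC=C | intermediate
6 | (5S)-2,5,9-trimethyl-5-(prop-2-en-1-yl)dec-2-ene-4,8-dione | CC(C)=CC(=O)[C@](C)(CC=C)CCC(=O)C(C)C | intermediate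
7 | (3S)-3,7-dimethyl-3-(3-methylbut-2-enoyl)-6-oxooctanal | CC(C)=CC(=O)[C@](C)(CC=O)CCC(=O)C(C)C | intermediate
8 | (5S)-2,5,9-trimethyl-5-[2-(trimethylsilyloxy)ethenyl]dec-2-ene-4,8-dione (E/Z mixture) | CC(C)=CC(=O)[C@](C)(C=CO[Si](C)(C)C)CCC(=O)C(C)C | intermediate
9 | (1R,2S,5R)-2-methyl-2-(3-methylbut-2-enoyl)-5-(propan-2-yl)-5-(trimethylsilyloxy)cyclopentane-1-carbaldehyde | O=C[C@@H]1[C@@](C)(C(=O)C=C(C)C)CC[C@@]1(O[Si](C)(C)C)C(C)C | intermediate
10 | (1R,2S,5R)-2-methyl-2-[3-methyl-1-(trimethylsilyloxy)buta-1,3-dien-1-yl]-5-(propan-2-yl)-5-(trimethylsilyloxy)cyclopentane-1-carbaldehyde | O=C[C@@H]1[C@@](C)(C(O[Si](C)(C)C)=CC(C)=C)CC[C@@]1(O[Si](C)(C)C)C(C)C | intermediate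
11 | (3R,3aS,4S,8aS)-6,8a-dimethyl-3-(propan-2-yl)-3,4-bis(trimethylsilyloxy)-2,3,3a,4,5,8a-hexahydroazulen-8(1H)-one | O=C1C=C(C)C[C@H](O[Si](C)(C)C)[C@@H]2[C@]1(C)CC[C@@]2(O[Si](C)(C)C)C(C)C | intermediate
12 | (3R,3aS,4S,8aS)-3,4-dihydroxy-6,8a-dimethyl-3-(propan-2-yl)-2,3,3a,4,5,8a-hexahydroazulen-8(1H)-one | O=C1C=C(C)C[C@H](O)[C@@H]2[C@]1(C)CC[C@@]2(O)C(C)C | intermediate
13 | 4-[(tert-butyldimethylsilyl)oxy]benzoic acid | OC(=O)c1ccc(O[Si](C)(C)C(C)(C)C)cc1 | starting material
14 | (3R,3aS,4S,8aS)-3-hydroxy-6,8a-dimethyl-8-oxo-3-(propan-2-yl)-1,2,3,3a,4,5,8,8a-octahydroazulen-4-yl 4-[(tert-butyldimethylsilyl)oxy]benzoate | O=C1C=C(C)C[C@H](OC(=O)c2ccc(O[Si](C)(C)C(C)(C)C)cc2)[C@@H]2[C@]1(C)CC[C@@]2(O)C(C)C | intermediate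
15 | (3R,3aS,4S,8S,8aS)-3,8-dihydroxy-6,8a-dimethyl-3-(propan-2-yl)-1,2,3,3a,4,5,8,8a-octahydroazulen-4-yl 4-[(tert-butyldimethylsilyl)oxy]benzoate | O[C@H]1C=C(C)C[C@H](OC(=O)c2ccc(O[Si](C)(C)C(C)(C)C)cc2)[C@@H]2[C@]1(C)CC[C@@]2(O)C(C)C | intermediate
16 | (2Z)-2-methylbut-2-enoic acid (angelic acid) | C/C=C(/C)C(=O)O | starting material
17 | (2Z)-2-methylbut-2-enoic 2,4,6-trichlorobenzoic anhydride | C/C=C(/C)C(=O)OC(=O)c1c(Cl)cc(Cl)cc1Cl | intermediate
18 | (3R,3aS,4S,8S,8aS)-3-hydroxy-6,8a-dimethyl-8-{[(2Z)-2-methylbut-2-enoyl]oxy}-3-(propan-2-yl)-1,2,3,3a,4,5,8,8a-octahydroazulen-4-yl 4-[(tert-butyldimethylsilyl)oxy]benzoate | C/C=C(/C)C(=O)O[C@H]1C=C(C)C[C@H](OC(=O)c2ccc(O[Si](C)(C)C(C)(C)C)cc2)[C@@H]2[C@]1(C)CC[C@@]2(O)C(C)C | intermediate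
19 | (3R,3aS,4S,8S,8aS)-3-hydroxy-6,8a-dimethyl-8-{[(2Z)-2-methylbut-2-enoyl]oxy}-3-(propan-2-yl)-1,2,3,3a,4,5,8,8a-octahydroazulen-4-yl 4-hydroxybenzoate (CNP0273650.10) | C/C=C(/C)C(=O)O[C@H]1C=C(C)C[C@H](OC(=O)c2ccc(O)cc2)[C@@H]2[C@]1(C)CC[C@@]2(O)C(C)C | target

## Step count and risk

Total steps: 9. Longest linear sequence: 9 (steps 1 to 9; compounds 4, 13 and 16 are bought).

**Step 5 (double cyclisation) is the most likely to fail.** The sequence depends on the aldehyde being silylated and cyclised before the isopropyl ketone is enolised, on γ- rather than α-attack of the siloxydiene, and on the stereochemical relay from C8a. The fallback separates the two ring closures and changes the activation mode. It sets out from 7: enamine catalysis with dibenzylammonium trifluoroacetate in toluene closes the cyclopentane to the hydroxy aldehyde F1. Et3SiOTf/Et3N then silylates the tertiary alcohol and converts the enone into the bis-triethylsilyl siloxydiene F2. BF3·OEt2 at −78 °C closes the seven-membered ring by vinylogous Mukaiyama aldol to the mono-silyl enone F3. HF·pyridine removes the remaining silyl ether, and the route is rejoined at 12.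

**Step 3 (asymmetric allylation) may give low enantiomeric excess.** The palladium enolate is acyclic, and its geometry is less well controlled than in the cyclic cases the ligand was developed for. The fallback gives up asymmetric catalysis for resolution. It sets out from 5: Pd(PPh3)4 in THF gives the racemic ketone F4, which is separated by preparative chromatography on a chiral stationary phase. The (R)-enantiomer F5 is set aside, and the (S)-enantiomer rejoins the route at 6.

**Step 7 (ketone reduction) may deliver hydride from the wrong face.** The seven-membered ring is flexible, so the bias from the angular methyl group may be weak or reversed. The fallback turns the wrong epimer into product by inversion. It sets out from 14: whichever hydride (for example LiBH(s-Bu)3) gives mainly the (8R)-alcohol F6 is used, and F6 is esterified with 16 under Mitsunobu conditions (PPh3, DIAD, toluene). Inversion at C8 gives the angelate directly, and the route is rejoined at 18 with step 8 skipped.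

## Further compounds

F1 | step 5 | (1R,2R,5S)-2-hydroxy-5-methyl-5-(3-methylbut-2-enoyl)-2-(propan-2-yl)cyclopentane-1-carbaldehyde | O=C[C@@H]1[C@@](C)(C(=O)C=C(C)C)CC[C@@]1(O)C(C)C
F2 | step 5 | (1R,2S,5R)-2-methyl-2-[3-methyl-1-(triethylsilyloxy)buta-1,3-dien-1-yl]-5-(propan-2-yl)-5-(triethylsilyloxy)cyclopentane-1-carbaldehyde | O=C[C@@H]1[C@@](C)(C(O[Si](CC)(CC)CC)=CC(C)=C)CC[C@@]1(O[Si](CC)(CC)CC)C(C)C
F3 | step 5 | (3R,3aS,4S,8aS)-4-hydroxy-6,8a-dimethyl-3-(propan-2-yl)-3-(triethylsilyloxy)-2,3,3a,4,5,8a-hexahydroazulen-8(1H)-one | O=C1C=C(C)C[C@H](O)[C@@H]2[C@]1(C)CC[C@@]2(O[Si](CC)(CC)CC)C(C)C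
F4 | step 3 | racemic 2,5,9-trimethyl-5-(prop-2-en-1-yl)dec-2-ene-4,8-dione | CC(C)=CC(=O)C(C)(CC=C)CCC(=O)C(C)C
F5 | step 3 | (5R)-2,5,9-trimethyl-5-(prop-2-en-1-yl)dec-2-ene-4,8-dione | CC(C)=CC(=O)[C@@](C)(CC=C)CCC(=O)C(C)C
F6 | step 7 | (3R,3aS,4S,8R,8aS)-3,8-dihydroxy-6,8a-dimethyl-3-(propan-2-yl)-1,2,3,3a,4,5,8,8a-octahydroazulen-4-yl 4-[(tert-butyldimethylsilyl)oxy]benzoate | O[C@@H]1C=C(C)C[C@H](OC(=O)c2ccc(O[Si](C)(C)C(C)(C)C)cc2)[C@@H]2[C@]1(C)CC[C@@]2(O)C(C)C
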